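All runs were generated by integration on assumed constants, noise included.

A ratio of two amounts is the quantity to read first: the top reading of complex with two exchanged in Monday's run over the top reading at c(starting complex) = 0.10 M.

| setting | Thursday's | Saturday's | Monday's | flask |
|---|---|---|---|---|
| starting complex | 0.10 M | 0.10 M | 0.20 M | 0.10 M |
| incoming ligand | 1.1 equiv | 1.1 equiv | 1.1 equiv | 1.10 equiv |
| leaving ligand | 5 equiv | 5 equiv | 5 equiv | 5.00 equiv |
| protic impurity | 0.010 M | 0.040 M | 0.020 M | 0.0200 M |
| remark | run made earlier | run made earlier | run made earlier |  |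
| time |  |  |  | 3.0 d |

| run | time / d | complex with two exchanged / % | complex with three exchanged / % | starting complex / % |
|---|---|---|---|---|
| Thursday's | 0.0278 | 5.0 | 0 | 58.9 |
| Thursday's | 0.0833 | 11.3 | 2.3 | 31.5 |
| Thursday's | 0.208 | 8.3 | 4.1 | 17.7 |
| Thursday's | 0.500 | 1.9 | 4.3 | 9.7 |
| Thursday's | 1.25 | 0 | 4.4 | 6.2 |
| Thursday's | 3.00 | 0.5 | 4.6 | 4.3 |
| Saturday's | 0.0278 | 5.5 | 0.9 | 53.5 |
| Saturday's | 0.0833 | 11.5 | 2.2 | 24.2 |
| Saturday's | 0.208 | 9.0 | 3.5 | 9.3 |
| Saturday's | 0.500 | 2.7 | 4.6 | 2.6 |
| Saturday's | 1.25 | 0 | 5.8 | 0 |
| Saturday's | 3.00 | 0.3 | 4.8 | 0 |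
| Monday's | 0.0278 | 10.2 | 0.7 | 40.6 |
| Monday's | 0.104 | 14.3 | 3.8 | 16.6 |
| Monday's | 0.333 | 2.5 | 5.4 | 8.8 |
| Monday's | 1.04 | 0.2 | 4.8 | 5.7 |
| Monday's | 3.00 | 0.2 | 5.5 | 3.0 |

(scatter of a reading: 0.5 percentage points)

- time up to 3.0 d at which complex with two exchanged stands highest
- the amount of complex with two exchanged, in percent of the starting complex charged, at that time

The second amount needs one correction first. With c(protic impurity) raised from 0.010 M to 0.040 M, the reading at 0.0833 d moves by 0.2 percentage points, less than the scatter of 0.5 points. The top readings of Thursday's and Saturday's runs therefore count as one, at 11.4%, and the c(protic impurity) of this flask lies between theirs. Monday's run tops at 14.3%, a ratio of 1.25. Set against the ratio of c(starting complex), that gives 0.327, the height exponent, an apparent order: the logarithm of the height ratio per logarithm of the concentration ratio. This flask shares Thursday's c(starting complex), so the exponent shifts nothing, and my reckoning is a peak just above 11.4%, between 0.0833 d and 0.208 d.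

The forecast puts the peak at 0.1 d (0.07 d to 0.14 d) with 11.9% (10.9% to 13.2%), holding that impurity “hardly moves the two-exchanged maximum”.

The flask peaks at 0.107 d with 11.7%.

    complex with two exchanged → decomposed reagent (k = 1.20 × 10⁻⁴ /s)
    protic impurity + starting complex → quenched substrate (k = 0.00160 /M/s)
    complex with one exchanged + incoming ligand → leaving ligand + complex with two exchanged (k = 0.00170 /M/s)
    starting complex + incoming ligand → leaving ligand + complex with one exchanged (k = 0.00190 /M/s)
    complex with two exchanged + incoming ligand → leaving ligand + complex with three exchanged (k = 7.30 × 10⁻⁴ /M/s)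
    2 starting complex → self-condensation product (k = 2.50 × 10⁻⁴ /M/s)

The quenching of starting complex by protic impurity makes no difference to the height in this flask. The same flask charged at 0.25 M of starting complex stands above the forecast's top of 13.2%. From 11.7%, the height exponent estimates 15.7% for that flask, whose highest amount of complex with two exchanged is 16.6%.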